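## Analysis of the target

- The target 27 is a 4,5-dihydro-furanoheliangolide-type ester built on a ten-membered carbocycle C1–C10. The locants used below are: C1 ketone carbon, C2 the =CH next to it, C3 the O-bearing sp2 carbon, C4 the CH(CH3), C5 the CH2, C6 the acyloxy CH, C7 and C8 the β- and γ-carbons of the lactone, C9 the exocyclic =CH, C10 the quaternary carbon, C11 the lactone α-carbon, C12 the lactone C=O, C13 the CH2OH.
- An ether oxygen bridges C3 and C10. It creates a furan-3(2H)-one (ring A) and a nine-membered oxacycle (ring B, five of its nine atoms sp2). C7–C8 is fused to a γ-ylidene butenolide (ring C), whose enol-ether double bond C8=C9 lies inside ring B and is E only because the ring holds C10 cis to C7.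
- There are three stereocentres, all S: C4 (methyl), C6 (ester oxygen) and the fully substituted C10 (CH3, O, C1, C9). C4 and C6 are 1,3-related (anti in the zigzag chain, cis once C3 and the C6 oxygen are tied into a γ-lactone). C10 is remote from both and communicates with them only through the conformation of ring B.
- Sensitive groups are the cross-conjugated ylidene butenolide (base, nucleophiles, reduction), the C6 ester (allylic and vinylogously β to the lactone carbonyl), two primary allylic alcohols, and the vinylogous ester of ring A with its γ-acidic C4–H.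
- The difficulties are the strained bridged ring B, the quaternary stereocentre C10 at its bridgehead, and the fact that ring C tolerates almost no carbon–carbon bond-forming conditions.
- The feature the plan exploits: both five-membered heterocycles are furans in a dearomatised or oxidised state. Ring A is a 2-methyl-3-hydroxyfuran alkylated at C10. Ring C (C7, C8, C11, C12 and the lactone oxygen) is the photooxygenation product of a 2,3,4-trisubstituted furan, in which C9 is a furfuryl carbon.

## Retrosynthetic reasoning

**Ring C as a furan (27 ⇐ 26 ⇐ 23).** The last skeletal operation is an oxidative dearomatisation, not a C–C bond formation. In 23 the atoms C8, C7, C11 and C12 form a furan. Photooxygenation adds two oxygen atoms across C8/C12. The endoperoxide 24 can lose only the C12 hydrogen, which fixes the lactone carbonyl at C12 and the hemiketal at C8 (25). Loss of water can then involve only C9 and gives C8=C9 with the ring-enforced geometry (26). Ring C thus appears after all base- and nucleophile-mediated chemistry; desilylation gives 27.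

**Ester bond at C6 (23 ⇐ 17 + 22).** The enoate would not survive the organolithium steps, so it is attached late to the exposed C6 hydroxyl of 17. The acid 22 comes from 18 through 19 and 21 by a Wittig reaction with 20.

**Key disconnection, C9–C10 (17 ⇐ 16 ⇐ 15 ⇐ 14).** The bond to the quaternary carbon is cut.
- In the furan series C9 is a furfuryl carbon, a natural electrophile.
- C10 is the α-carbon of a ketone whose enolate is an aromatic 3-oxidofuran, a natural nucleophile.
- Cutting here removes ring B and the quaternary stereocentre together and leaves 14, a chain of two heteroaromatic rings with two stereocentres.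
- The forward reaction has to close a nine-membered ring by C-alkylation, choose one face of the planar furanolate (controlled by C6) and prefer carbon over oxygen.

**Ring A (14 ⇐ 13 ⇐ 12 ⇐ 10 + 11).** The O–C3 and C2–C3 bonds are cut: furanone 13 is the cycloisomerisation product of γ-hydroxy ynone 12, which comes from Weinreb amide 10 and alkynol 11. C10 is left unset on purpose, because it is enolised in the key step.

**The C3–C6 unit as a cis lactone (10 ⇐ 9 ⇐ 8 ⇐ 7 ⇐ 4 + 5).** C3, C4, C5, C6 and the methyl group are recognised as the cis-α-methyl-γ-butyrolactone 8. Cutting C5–C6 leads to furylmethanol 4 and acrylate 5. A catalytic asymmetric carbonyl 2-(alkoxycarbonyl)allylation sets C6, and hydrogenation of 7 relays it to C4.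

**The furan core (4 ⇐ 3 ⇐ 2 ⇐ 1).** The three CH2O groups on adjacent furan carbons are differentiated starting from the symmetrical diol 1: monosilylation, then alkoxide-directed lithiation and hydroxymethylation forms C8–C9, then the less hindered alcohol is silylated.

## Alternatives that were turned down

**Alternative 1:** the textbook cut at C6–C7 of ring B.
- Forward key step: intramolecular Nozaki–Hiyama–Kishi reaction of iodo-aldehyde A1 (CrCl2, catalytic NiCl2), closing the nine-membered ring with formation of the C6 carbinol, then the same furan oxidation.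
- Turned down because the quaternary C10 has to be made beforehand by a separate auxiliary-based alkylation and ring A built around it, which costs about five more steps before the ring closure.
- The closure creates C6 from an sp2 carbon that has no substituent to steer it, so its configuration depends on remote C4 and C10; a correction by oxidation and reduction adds two steps.
- The furyl–chromium species is flanked by two ortho substituents and should add slowly.

**Alternative 2:** closure of the ten-membered carbocycle at C1–C2 and transannular formation of ring A.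
- Forward key step: intramolecular acetylide-to-aldehyde addition and oxidation to the cyclic hydroxy ynone A2, then gold-catalysed transannular 5-endo cyclisation of the C10 hydroxyl onto C3.
- Turned down because the linear C1–C2≡C3–C4 unit and the planar fused furan must fit into one ten-membered ring, so the closure is strained.
- Ring closure takes three operations, C10 again has to be bought by an auxiliary, and the C4 stereocentre sits next to the ynone carbonyl where it can epimerise.
- The ring closure gains no stereochemical information.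

**Alternative 3:** cut at C9–C10 and O–C7 in the sense of an oxonium ylide ring expansion.
- Forward key step: Cu(hfacac)2-catalysed decomposition of the tetrahydropyranyl diazoketone A3 to a bicyclic oxonium ylide, whose [2,3]-sigmatropic shift expands the six-membered ether into the oxa-bridged nine-membered ring and sets C10 by relay from C3.
- It is attractive because ring B and C10 arise in one step, but the product carries C7=C8 as a plain alkene and a saturated C2–C3.
- The whole of ring C (C11–C13, the lactone oxygen on C8, C8=C9) would have to be built on the medium ring afterwards, at least six further steps, and ring A still has to be dehydrogenated.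
- The α-methyl diazoketone is prone to 1,2-hydride shift, and two of the four stereocentres of the pyran are made only to be destroyed.

Key step: step 11

## Remarks before the steps

- Abbreviations in names: TBS = tert-butyldimethylsilyl, TBDPS = tert-butyldiphenylsilyl, Ar = 2-(TBSOCH2)-4-(TBDPSOCH2)furan-3-yl.
- Assumption: (S)-SEGPHOS is taken to give the 6S carbinol in step 4 by analogy with other aryl methanols; if the sense is the opposite, (R)-SEGPHOS is used and nothing else changes.
- Compound 5 is a catalogue compound; otherwise it is one acetylation away from ethyl 2-(hydroxymethyl)acrylate.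

## Route

Step 1
Reactants: 1 furan-3,4-diyldimethanol
Product: 2 [4-(TBDPSOCH2)furan-3-yl]methanol
Conditions: NaH (1 equiv), THF, 0 °C to rt; TBDPSCl (1 equiv)
Reagents that add atoms: tert-butyl(chloro)diphenylsilane CC(C)(C)[Si](Cl)(c1ccccc1)c1ccccc1
Why: Monosilylation of a symmetrical diol through its sparingly soluble monosodium alkoxide favours the mono-ether; the TBDPS ether marks the future C13 oxygen and stays until the last step.

Step 2
Reactants: 2 [4-(TBDPSOCH2)furan-3-yl]methanol
Product: 3 [4-(TBDPSOCH2)furan-2,3-diyl]dimethanol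
Conditions: n-BuLi (2.2 equiv), THF, -78 to 0 °C; (CH2O)n, -78 °C to rt; H2O
Reagents that add atoms: formaldehyde (as paraformaldehyde) C=O
Why: Alkoxide-directed ortho-lithiation: the lithium alkoxide of the free hydroxymethyl group directs the second equivalent of base to the adjacent α-position (C8) rather than to the α-position next to the bulky silyl ether, and trapping with formaldehyde installs C9 as a hydroxymethyl group.

Step 3
Reactants: 3 [4-(TBDPSOCH2)furan-2,3-diyl]dimethanol
Product: 4 [2-(TBSOCH2)-4-(TBDPSOCH2)furan-3-yl]methanol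
Conditions: TBSCl (1.05 equiv), imidazole, CH2Cl2, -30 °C
Reagents that add atoms: tert-butyl(chloro)dimethylsilane CC(C)(C)[Si](C)(C)Cl
Why: Kinetic silylation: the C9 hydroxyl has one ring substituent beside it and the C6 hydroxyl has two, so one equivalent of the bulky chlorosilane at low temperature should take the less hindered furfuryl alcohol.

Step 4
Reactants: 4 [2-(TBSOCH2)-4-(TBDPSOCH2)furan-3-yl]methanol; 5 ethyl 2-(acetoxymethyl)prop-2-enoate
Product: 7 (5S)-5-Ar-3-methylideneoxolan-2-one, via hydroxy ester 6 (not isolated)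
Conditions: [Ir(cod)Cl]2 (2.5 mol %), (S)-SEGPHOS (5 mol %), 4-cyano-3-nitrobenzoic acid (10 mol %), Cs2CO3 (20 mol %), THF, 70 °C
Reagents that add atoms: none
Why: Iridium-catalysed transfer-hydrogenative carbonyl 2-(alkoxycarbonyl)allylation: the alcohol is dehydrogenated to the aldehyde, the π-allyl iridium species from 5 adds under control of the chiral bisphosphine to set C6 (S), and the resulting alkoxide of 6 lactonises on the ethyl ester; C5–C6 is formed without a separate oxidation step.

Step 5
Reactants: 7 (5S)-5-Ar-3-methylideneoxolan-2-one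
Product: 8 (3S,5S)-5-Ar-3-methyloxolan-2-one
Conditions: H2 (1 atm), RhCl(PPh3)3 (5 mol %), benzene/EtOH, rt
Reagents that add atoms: none
Why: Homogeneous hydrogenation of the exocyclic alkene from the face opposite the C6 furyl group gives the cis lactone, so C4 (S) is relayed from C6; the cis isomer is also the thermodynamic one, so any trans isomer can be equilibrated with DBU, and the rhodium catalyst avoids hydrogenolysis of the furfuryl C–O bonds.

Step 6
Reactants: 8 (3S,5S)-5-Ar-3-methyloxolan-2-one
Product: 9 (2S,4S)-4-Ar-4-hydroxy-N-methoxy-N,2-dimethylbutanamide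
Conditions: MeNHOMe·HCl, i-PrMgCl, THF, -20 to 0 °C
Reagents that add atoms: N,O-dimethylhydroxylamine hydrochloride CNOC.Cl
Why: Aminolysis of the lactone by the chloromagnesium amide (Weinreb amide formation) frees the C6 hydroxyl and turns C3 into an acyl donor that accepts one carbanion only; the C4 centre is not enolised under these conditions.

Step 7
Reactants: 9 (2S,4S)-4-Ar-4-hydroxy-N-methoxy-N,2-dimethylbutanamide
Product: 10 (2S,4S)-4-Ar-4-(TBSO)-N-methoxy-N,2-dimethylbutanamide
Conditions: TBSOTf, 2,6-lutidine, CH2Cl2, -78 °C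
Reagents that add atoms: tert-butyldimethylsilyl trifluoromethanesulfonate CC(C)(C)[Si](C)(C)OS(=O)(=O)C(F)(F)F
Why: Silyl triflate silylation of the hindered secondary alcohol prevents relactonisation and installs the bulky C6 substituent that later steers the key step.

Step 8
Reactants: 10 (2S,4S)-4-Ar-4-(TBSO)-N-methoxy-N,2-dimethylbutanamide; 11 but-3-yn-2-ol (racemic)
Product: 12 (6S,8S)-8-Ar-8-(TBSO)-2-hydroxy-6-methyloct-3-yn-5-one (C2 epimers)
Conditions: 11 (3 equiv), n-BuLi (6 equiv), THF, -78 to -30 °C; then 10; aq. NH4Cl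
Reagents that add atoms: none
Why: Addition of the dilithiated alkynol to the Weinreb amide stops at the chelated tetrahedral intermediate and gives the γ-hydroxy ynone on work-up; the new bond is C2–C3, and the C10 carbinol is deliberately racemic because this centre is enolised in step 11.

Step 9
Reactants: 12 (6S,8S)-8-Ar-8-(TBSO)-2-hydroxy-6-methyloct-3-yn-5-one (C2 epimers)
Product: 13 5-[(2S,4S)-4-Ar-4-(TBSO)butan-2-yl]-2-methylfuran-3(2H)-one (C2 epimers)
Conditions: (p-CF3C6H4)3PAuCl (5 mol %), AgOTf (5 mol %), toluene, rt
Reagents that add atoms: none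
Why: Gold-catalysed cycloisomerisation of a γ-hydroxy alkynone to a furan-3(2H)-one (formal hydration of the alkyne at C1 and cyclodehydration of the C10 hydroxyl onto C3); the neutral conditions keep the three silyl ethers and the C4 stereocentre.

Step 10
Reactants: 13 5-[(2S,4S)-4-Ar-4-(TBSO)butan-2-yl]-2-methylfuran-3(2H)-one (C2 epimers)
Product: 14 5-{(2S,4S)-4-(TBSO)-4-[2-(hydroxymethyl)-4-(TBDPSOCH2)furan-3-yl]butan-2-yl}-2-methylfuran-3(2H)-one (C2 epimers)
Conditions: HF·pyridine, pyridine, THF, 0 °C
Reagents that add atoms: none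
Why: Buffered HF cleaves the primary furfuryl TBS ether much faster than the hindered secondary TBS ether and the TBDPS ether, which frees only the C9 hydroxyl.

Step 11
Reactants: 14 5-{(2S,4S)-4-(TBSO)-4-[2-(hydroxymethyl)-4-(TBDPSOCH2)furan-3-yl]butan-2-yl}-2-methylfuran-3(2H)-one (C2 epimers)
Product: 16 (4S,6S,10S)-6-(TBSO)-13-(TBDPSO)-3,10:8,12-diepoxygermacra-2,7,11-trien-1-one, via furfuryl chloride 15 (not isolated)
Conditions: MsCl, 2,4,6-collidine, LiCl, DMF, 0 °C; crude chloride in MeCN added over 12 h to Cs2CO3, n-Bu4NI (20 mol %), MeCN, 45 °C, final 2 mM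
Reagents that add atoms: none
Why: Mesylation with in situ chloride exchange converts the furfuryl alcohol into chloride 15; under high dilution Cs2CO3 removes the C10 hydrogen of the furanone (the anion is an aromatic 3-oxidofuran), the iodide catalyst makes the electrophile more reactive, and C10 attacks C9 in an intramolecular SN2 displacement. The closest known reaction type is the C2-alkylation of 2-substituted furan-3(2H)-ones and benzofuran-3(2H)-ones by benzylic halides, together with medium-ring closure by alkylation of a stabilised carbanion. The new C9–C10 bond closes the nine-membered oxacycle of ring B in a 9-exo-tet mode (the ten-membered carbocycle closes with it) and turns the flat furanolate into ring A with its quaternary carbon. C10 is the only new stereocentre and is controlled by C6: in the bridged transition state C6 lies above the furanolate ring, its inward valence points into the π face and can hold only hydrogen, so the OTBS group must point outward, and for the 6S configuration this puts the tether over the face that gives 10S; the 4S methyl group lies on the periphery in this arrangement, so the two existing centres are matched. The step needs C- rather than O-alkylation; O-alkylation would give a metacyclophane-type 3-alkoxyfuran whose seven-atom bridge has to leave in the plane of an aromatic ring, which is far more strained than the C-alkylated product, where the bridge leaves an sp3 carbon perpendicular to the ring. Closure through C4 to a six-membered ring is avoided because the weak base cannot form the extended dienolate, and intermolecular alkylation is suppressed by slow addition.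

Step 12
Reactants: 16 (4S,6S,10S)-6-(TBSO)-13-(TBDPSO)-3,10:8,12-diepoxygermacra-2,7,11-trien-1-one
Product: 17 (4S,6S,10S)-13-(TBDPSO)-6-hydroxy-3,10:8,12-diepoxygermacra-2,7,11-trien-1-one
Conditions: HF·pyridine, THF, 0 °C to rt
Reagents that add atoms: none
Why: Acidic fluoride removes the secondary TBS ether while the primary TBDPS ether, far more stable under these conditions, remains; C10 is now quaternary, so ring A has no enolisable α-position left.

Step 13
Reactants: 18 1-hydroxypropan-2-one
Product: 19 1-(TBDPSO)propan-2-one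
Conditions: TBDPSCl, imidazole, DMF, rt
Reagents that add atoms: tert-butyl(chloro)diphenylsilane CC(C)(C)[Si](Cl)(c1ccccc1)c1ccccc1
Why: Standard silylation of a primary alcohol; the same silyl group as on C13 allows one global deprotection at the end.

Step 14
Reactants: 19 1-(TBDPSO)propan-2-one; 20 ethyl (triphenylphosphoranylidene)acetate
Product: 21 ethyl (2E)-4-(TBDPSO)-3-methylbut-2-enoate
Conditions: toluene, 90 °C
Reagents that add atoms: none
Why: Wittig olefination with a stabilised ylide places the ester trans to the larger CH2OSi substituent and should give the E-alkene of the side chain.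

Step 15
Reactants: 21 ethyl (2E)-4-(TBDPSO)-3-methylbut-2-enoate
Product: 22 (2E)-4-(TBDPSO)-3-methylbut-2-enoic acid
Conditions: LiOH, THF/MeOH/H2O, rt; then 1 M HCl, 0 °C
Reagents that add atoms: lithium hydroxide [Li+].[OH-]
Why: Saponification of the ethyl ester; the primary TBDPS ether tolerates lithium hydroxide at room temperature and a brief cold acidification.

Step 16
Reactants: 17 (4S,6S,10S)-13-(TBDPSO)-6-hydroxy-3,10:8,12-diepoxygermacra-2,7,11-trien-1-one; 22 (2E)-4-(TBDPSO)-3-methylbut-2-enoic acid
Product: 23 (4S,6S,10S)-13-(TBDPSO)-3,10:8,12-diepoxy-1-oxogermacra-2,7,11-trien-6-yl (2E)-4-(TBDPSO)-3-methylbut-2-enoate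
Conditions: DIC, DMAP (cat.), CH2Cl2, 0 °C to rt
Reagents that add atoms: none
Why: Steglich esterification of the outward-pointing C6 hydroxyl with retention at C6; carbodiimide activation avoids the vinylketene pathway that could deconjugate or isomerise the enoate.

Step 17
Reactants: 23 (4S,6S,10S)-13-(TBDPSO)-3,10:8,12-diepoxy-1-oxogermacra-2,7,11-trien-6-yl (2E)-4-(TBDPSO)-3-methylbut-2-enoate
Product: 26 (4S,6S,8E,10S)-13-(TBDPSO)-3,10-epoxy-1-oxogermacra-2,7(11),8-trien-12,8-olid-6-yl (2E)-4-(TBDPSO)-3-methylbut-2-enoate, via endoperoxide 24 (not isolated), via hydroxybutenolide 25 (not isolated)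
Conditions: O2, visible light, tetraphenylporphyrin (cat.), i-Pr2NEt, CH2Cl2, -78 °C; then MsCl, Et3N, -40 to 0 °C
Reagents that add atoms: dioxygen O=O
Why: Singlet oxygen adds in a [4+2] cycloaddition to the furan, the most electron-rich π system (the enone of ring A and the enoate are inert), and base-induced Kornblum–DeLaMare fragmentation can remove only the C12 hydrogen, so it gives the C12 lactone carbonyl and the C8 hemiketal. Sulfonylation of the hemiketal hydroxyl and loss of a C9 proton then give the ylidene butenolide, whose C8=C9 geometry is fixed by ring B.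

Step 18
Reactants: 26 (4S,6S,8E,10S)-13-(TBDPSO)-3,10-epoxy-1-oxogermacra-2,7(11),8-trien-12,8-olid-6-yl (2E)-4-(TBDPSO)-3-methylbut-2-enoate
Product: 27 (4S,6S,8E,10S)-3,10-epoxy-13-hydroxy-1-oxogermacra-2,7(11),8-trien-12,8-olid-6-yl (2E)-4-hydroxy-3-methylbut-2-enoate
Conditions: HF·pyridine, pyridine, THF, rt
Reagents that add atoms: none
Why: Global desilylation of the two primary TBDPS ethers with buffered, non-basic fluoride, which should leave the ylidene butenolide, the C6 ester and the furanone untouched.

## Compound list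

1 | furan-3,4-diyldimethanol | OCc1cocc1CO | starting material
2 | [4-(TBDPSOCH2)furan-3-yl]methanol | OCc1cocc1CO[Si](c1ccccc1)(c1ccccc1)C(C)(C)C | intermediate
3 | [4-(TBDPSOCH2)furan-2,3-diyl]dimethanol | OCc1c(CO)occ1CO[Si](c1ccccc1)(c1ccccc1)C(C)(C)C | intermediate
4 | [2-(TBSOCH2)-4-(TBDPSOCH2)furan-3-yl]methanol | OCc1c(CO[Si](C)(C)C(C)(C)C)occ1CO[Si](c1ccccc1)(c1ccccc1)C(C)(C)C | intermediate
5 | ethyl 2-(acetoxymethyl)prop-2-enoate | C=C(COC(C)=O)C(=O)OCC | starting material
6 | ethyl (4S)-4-Ar-4-hydroxy-2-methylidenebutanoate | CCOC(=O)C(=C)C[C@H](O)c1c(CO[Si](C)(C)C(C)(C)C)occ1CO[Si](c1ccccc1)(c1ccccc1)C(C)(C)C | intermediate (not isolated)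
7 | (5S)-5-Ar-3-methylideneoxolan-2-one | O=C1O[C@H](c2c(CO[Si](C)(C)C(C)(C)C)occ2CO[Si](c2ccccc2)(c2ccccc2)C(C)(C)C)CC1=C | intermediate
8 | (3S,5S)-5-Ar-3-methyloxolan-2-one (cis) | O=C1O[C@H](c2c(CO[Si](C)(C)C(C)(C)C)occ2CO[Si](c2ccccc2)(c2ccccc2)C(C)(C)C)C[C@@H]1C | intermediate
9 | (2S,4S)-4-Ar-4-hydroxy-N-methoxy-N,2-dimethylbutanamide | CON(C)C(=O)[C@@H](C)C[C@H](O)c1c(CO[Si](C)(C)C(C)(C)C)occ1CO[Si](c1ccccc1)(c1ccccc1)C(C)(C)C | intermediate
10 | (2S,4S)-4-Ar-4-(TBSO)-N-methoxy-N,2-dimethylbutanamide | CON(C)C(=O)[C@@H](C)C[C@H](O[Si](C)(C)C(C)(C)C)c1c(CO[Si](C)(C)C(C)(C)C)occ1CO[Si](c1ccccc1)(c1ccccc1)C(C)(C)C | intermediate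
11 | but-3-yn-2-ol (racemic) | CC(O)C#C | starting material
12 | (6S,8S)-8-Ar-8-(TBSO)-2-hydroxy-6-methyloct-3-yn-5-one (C2 epimers) | CC(O)C#CC(=O)[C@@H](C)C[C@H](O[Si](C)(C)C(C)(C)C)c1c(CO[Si](C)(C)C(C)(C)C)occ1CO[Si](c1ccccc1)(c1ccccc1)C(C)(C)C | intermediate
13 | 5-[(2S,4S)-4-Ar-4-(TBSO)butan-2-yl]-2-methylfuran-3(2H)-one (C2 epimers) | CC1OC(=CC1=O)[C@@H](C)C[C@H](O[Si](C)(C)C(C)(C)C)c1c(CO[Si](C)(C)C(C)(C)C)occ1CO[Si](c1ccccc1)(c1ccccc1)C(C)(C)C | intermediate
14 | 5-{(2S,4S)-4-(TBSO)-4-[2-(hydroxymethyl)-4-(TBDPSOCH2)furan-3-yl]butan-2-yl}-2-methylfuran-3(2H)-one (C2 epimers) | CC1OC(=CC1=O)[C@@H](C)C[C@H](O[Si](C)(C)C(C)(C)C)c1c(CO)occ1CO[Si](c1ccccc1)(c1ccccc1)C(C)(C)C | intermediate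
15 | 5-{(2S,4S)-4-(TBSO)-4-[2-(chloromethyl)-4-(TBDPSOCH2)furan-3-yl]butan-2-yl}-2-methylfuran-3(2H)-one (C2 epimers) | CC1OC(=CC1=O)[C@@H](C)C[C@H](O[Si](C)(C)C(C)(C)C)c1c(CCl)occ1CO[Si](c1ccccc1)(c1ccccc1)C(C)(C)C | intermediate (not isolated)
16 | (4S,6S,10S)-6-(TBSO)-13-(TBDPSO)-3,10:8,12-diepoxygermacra-2,7,11-trien-1-one | CC(C)(C)[Si](C)(C)O[C@H]1C[C@H](C)C2=CC(=O)[C@](C)(Cc3occ(CO[Si](c4ccccc4)(c4ccccc4)C(C)(C)C)c31)O2 | intermediate
17 | (4S,6S,10S)-13-(TBDPSO)-6-hydroxy-3,10:8,12-diepoxygermacra-2,7,11-trien-1-one | O[C@H]1C[C@H](C)C2=CC(=O)[C@](C)(Cc3occ(CO[Si](c4ccccc4)(c4ccccc4)C(C)(C)C)c31)O2 | intermediate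
18 | 1-hydroxypropan-2-one | CC(=O)CO | starting material
19 | 1-(TBDPSO)propan-2-one | CC(=O)CO[Si](c1ccccc1)(c1ccccc1)C(C)(C)C | intermediate
20 | ethyl (triphenylphosphoranylidene)acetate | CCOC(=O)C=P(c1ccccc1)(c1ccccc1)c1ccccc1 | starting material
21 | ethyl (2E)-4-(TBDPSO)-3-methylbut-2-enoate | C/C(=C\C(=O)OCC)CO[Si](c1ccccc1)(c1ccccc1)C(C)(C)C | intermediate
22 | (2E)-4-(TBDPSO)-3-methylbut-2-enoic acid | C/C(=C\C(=O)O)CO[Si](c1ccccc1)(c1ccccc1)C(C)(C)C | intermediate
23 | (4S,6S,10S)-13-(TBDPSO)-3,10:8,12-diepoxy-1-oxogermacra-2,7,11-trien-6-yl (2E)-4-(TBDPSO)-3-methylbut-2-enoate | C/C(=C\C(=O)O[C@H]1C[C@H](C)C2=CC(=O)[C@](C)(Cc3occ(CO[Si](c4ccccc4)(c4ccccc4)C(C)(C)C)c31)O2)CO[Si](c1ccccc1)(c1ccccc1)C(C)(C)C | intermediate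
24 | 8,12-epidioxy adduct of 23 (2,3,7-trioxabicyclo[2.2.1]hept-5-ene spanning C8 and C12; bridgehead configurations not specified) | C/C(=C\C(=O)O[C@H]1C[C@H](C)C2=CC(=O)[C@](C)(CC35OC(OO5)C(CO[Si](c4ccccc4)(c4ccccc4)C(C)(C)C)=C31)O2)CO[Si](c1ccccc1)(c1ccccc1)C(C)(C)C | intermediate (not isolated)
25 | (4S,6S,10S)-13-(TBDPSO)-3,10-epoxy-8-hydroxy-1-oxogermacra-2,7(11)-dien-12,8-olid-6-yl (2E)-4-(TBDPSO)-3-methylbut-2-enoate (C8 epimers) | C/C(=C\C(=O)O[C@H]1C[C@H](C)C2=CC(=O)[C@](C)(CC3(O)OC(=O)C(CO[Si](c4ccccc4)(c4ccccc4)C(C)(C)C)=C31)O2)CO[Si](c1ccccc1)(c1ccccc1)C(C)(C)C | intermediate (not isolated)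
26 | (4S,6S,8E,10S)-13-(TBDPSO)-3,10-epoxy-1-oxogermacra-2,7(11),8-trien-12,8-olid-6-yl (2E)-4-(TBDPSO)-3-methylbut-2-enoate | C/C(=C\C(=O)O[C@H]1C[C@H](C)C2=CC(=O)[C@](C)(/C=C3/OC(=O)C(CO[Si](c4ccccc4)(c4ccccc4)C(C)(C)C)=C31)O2)CO[Si](c1ccccc1)(c1ccccc1)C(C)(C)C | intermediate
27 | (4S,6S,8E,10S)-3,10-epoxy-13-hydroxy-1-oxogermacra-2,7(11),8-trien-12,8-olid-6-yl (2E)-4-hydroxy-3-methylbut-2-enoate | C/C(=C\C(=O)O[C@H]1C[C@H](C)C2=CC(=O)[C@](C)(/C=C3/OC(=O)C(CO)=C31)O2)CO | target

## Step count and least certain steps

Total step count: 18. Longest linear sequence: 15 (steps 1–12 and 16–18); steps 13–15 form the side-chain branch.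

**Step 11 (key step).**
- What may go wrong: the nine-membered ring closes too slowly, so that intermolecular alkylation and solvolytic loss of the furfuryl chloride take over. The latter includes attack of the neighbouring C6 silyl ether oxygen on C9. Attack on the wrong face of the furanolate is the second risk.
- Fallback: it sets out from 14. Methyl chloroformate and pyridine give the methyl carbonate F1. Under zerovalent palladium (Pd2(dba)3, DPEphos, toluene, 60 °C, high dilution) F1 ionises to an η3-furfuryl palladium complex; the methoxide set free deprotonates the furanone and the soft furanolate attacks C9.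
- This Tsuji–Trost-type furfurylic substitution needs no free halide, keeps the electrophile in reversible equilibrium, and allows a chiral C2-symmetric diphosphine to add catalyst control to the facial selectivity. It comes back to the route at 16.

**Step 4.**
- What may go wrong: sluggish dehydrogenation or allylation of the doubly ortho-substituted furylmethanol, or insufficient enantioselectivity.
- Fallback: it sets out from 4. MnO2 oxidation gives the aldehyde F2. A zinc-mediated Barbier reaction with ethyl 2-(bromomethyl)acrylate gives the racemic hydroxy ester F3. Dess–Martin oxidation gives the keto ester F4.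
- Corey–Bakshi–Shibata reduction of F4 ((R)-methyl oxazaborolidine, catecholborane, -40 °C; aryl large, CH2 small) sets 6S by reagent control. It comes back at 6, which lactonises to 7.

**Step 9.**
- What may go wrong: gold activation of the electron-rich furan or loss of a silyl ether competing with the cyclisation, and epimerisation at C4 of the ynone.
- Fallback: it sets out from 10. Acylation of the dianion of 3-hydroxybutan-2-one (LDA, 2 equiv, THF, -78 °C) by the Weinreb amide gives the hydroxy diketone F5. Cyclodehydration with PPTS in benzene closes ring A by the Claisen-type route without an alkyne and comes back at 13.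

**Step 17.**
- What may go wrong: over-oxidation, an ene reaction of singlet oxygen with the side-chain alkene, or incomplete dehydration of the hemiketal.
- Fallback: it sets out from 23. Dimethyldioxirane (acetone, -78 °C) opens the furan to the Z-keto-enal F6. Pinnick oxidation (NaClO2, NaH2PO4, 2-methylbut-2-ene) converts the C12 aldehyde into the acid, which closes on the C8 ketone and comes back at 25; dehydration as in step 17 then gives 26.

## Further compounds

F1 | step 11 | methyl carbonate of alcohol 14 (2-[(methoxycarbonyl)oxymethyl]furan; C2 epimers of the furanone) | CC1OC(=CC1=O)[C@@H](C)C[C@H](O[Si](C)(C)C(C)(C)C)c1c(COC(=O)OC)occ1CO[Si](c1ccccc1)(c1ccccc1)C(C)(C)C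
F2 | step 4 | 2-(TBSOCH2)-4-(TBDPSOCH2)furan-3-carbaldehyde | O=Cc1c(CO[Si](C)(C)C(C)(C)C)occ1CO[Si](c1ccccc1)(c1ccccc1)C(C)(C)C
F3 | step 4 | ethyl 4-Ar-4-hydroxy-2-methylidenebutanoate (racemic) | CCOC(=O)C(=C)CC(O)c1c(CO[Si](C)(C)C(C)(C)C)occ1CO[Si](c1ccccc1)(c1ccccc1)C(C)(C)C
F4 | step 4 | ethyl 4-Ar-2-methylidene-4-oxobutanoate | CCOC(=O)C(=C)CC(=O)c1c(CO[Si](C)(C)C(C)(C)C)occ1CO[Si](c1ccccc1)(c1ccccc1)C(C)(C)C
F5 | step 9 | (6S,8S)-8-Ar-8-(TBSO)-2-hydroxy-6-methyloctane-3,5-dione (C2 epimers) | CC(O)C(=O)CC(=O)[C@@H](C)C[C@H](O[Si](C)(C)C(C)(C)C)c1c(CO[Si](C)(C)C(C)(C)C)occ1CO[Si](c1ccccc1)(c1ccccc1)C(C)(C)C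
F6 | step 17 | Z-keto-enal from oxidative opening of the furan of 23 (C8 ketone and C12 aldehyde cis on C7=C11) | C/C(=C\C(=O)O[C@H]1C[C@H](C)C2=CC(=O)[C@](C)(CC(=O)/C1=C(/CO[Si](c3ccccc3)(c3ccccc3)C(C)(C)C)C=O)O2)CO[Si](c1ccccc1)(c1ccccc1)C(C)(C)C
A1 | alternative 1 | (2S)-2-{[3-iodo-4-(TBDPSOCH2)furan-2-yl]methyl}-2-methyl-5-[(2S)-4-oxobutan-2-yl]furan-3(2H)-one | O=CC[C@H](C)C1=CC(=O)[C@](C)(Cc2occ(CO[Si](c3ccccc3)(c3ccccc3)C(C)(C)C)c2I)O1
A2 | alternative 2 | (4S,6S,10S)-6-(TBSO)-13-(TBDPSO)-10-hydroxy-8,12-epoxygermacra-7,11-dien-2-yn-1-one | C[C@H]1C[C@H](O[Si](C)(C)C(C)(C)C)c2c(C[C@](C)(O)C(=O)C#C1)occ2CO[Si](c1ccccc1)(c1ccccc1)C(C)(C)C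
A3 | alternative 3 | 3-diazo-1-[(2S,3S,5S,6R)-5-(TBSO)-6-ethenyl-3-methyloxan-2-yl]butan-2-one | C=C[C@H]1O[C@@H](CC(=O)C(C)=[N+]=[N-])[C@@H](C)C[C@@H]1O[Si](C)(C)C(C)(C)C
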